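**Plan**

1. Numbering used here: lactone carbonyl C1, ring CH C2, ring carbon bearing CH2OH C3, ring CH–O C4, then the chain C5 to C19. Retrosynthetic cuts, in order: C3–CH2OH (Stille hydroxymethylation of a β-iodobutenolide), ring O–C4 (lactone closure), C1–C2 (carbonylation of a propargylic mesylate), C6=C7 (Wittig), C8–C9 (hydrazone alkylation with farnesyl bromide), ω-C–H (SeO2).
2. Enabling feature: the O–C1(=O)–C2H=C3–C4H array of the furan-2(5H)-one ring is a cyclised 2,3-allenoic acid C1–C2=C3=C4. The carboxyl oxygen can reach C4 only from the side on which the carboxyl sits, and the central allene carbon C3 (the future β-carbon) takes up iodine as the handle for CH2OH.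
3. Forward order: fragment A (C7–C19 α-silyloxy ketone) from hydroxyacetone and farnesyl bromide; fragment B (C2–C6 phosphonium salt with the C4 carbinol and the alkyne) from 3-chloropropanoyl chloride; Wittig union; C1 added as CO; the only ring is closed near the end.
4. Stereochemistry: C4 comes from asymmetric transfer hydrogenation of an ynone ((S)-carbinol). It is relayed by anti SN2′ carbonylation into the (aR)-allene axis and by the ring closure back into (R)-C4 (net inversion). The 6Z olefin comes from the α-silyloxy-ketone Wittig, 10E/14E from farnesyl bromide, 18E from the SeO2 oxidation.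

Key step: step 14

Remark: the allene axis of 22 (and F5) is written in SMILES with the extended tetrahedral descriptor on the central carbon and explicit hydrogens on the terminal carbons.

**Route**

Step 1
Reactants: 1 hydroxyacetone
Product: 2 1-[(tert-butyldiphenylsilyl)oxy]propan-2-one
Conditions: TBDPSCl, imidazole, CH2Cl2, 0 °C to rt
Reagents that add atoms: tert-butyl(chloro)diphenylsilane, CC(C)(C)[Si](Cl)(c1ccccc1)c1ccccc1
Why: Standard O-silylation of a primary alcohol; the bulky, acid-stable silyl group later shields the oxygenated α-carbon and survives to the last step.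

Step 2
Reactants: 2 1-[(tert-butyldiphenylsilyl)oxy]propan-2-one
Product: 3 N,N-dimethylhydrazone of 2
Conditions: Me2NNH2, AcOH (cat.), EtOH, reflux
Reagents that add atoms: N,N-dimethylhydrazine, CN(C)N
Why: Hydrazone formation turns the ketone into an aza-enolate precursor that can be alkylated once, at the methyl carbon.

Step 3
Reactants: 3 N,N-dimethylhydrazone of 2; 4 (2E,6E)-farnesyl bromide
Product: 7 (5E,9E)-1-[(tert-butyldiphenylsilyl)oxy]-6,10,14-trimethylpentadeca-5,9,13-trien-2-one, via lithium aza-enolate 5 (not isolated), via farnesylated hydrazone 6 (not isolated)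
Conditions: LiN(i-Pr)2, THF, −78 to 0 °C; then 4, −78 °C to rt; then aq. oxalic acid, Et2O, rt
Reagents that add atoms: water, O
Why: Kinetic deprotonation of the dimethylhydrazone at the unhindered methyl group and SN2 alkylation by the primary allylic bromide (hydrazone aza-enolate alkylation) should form C8–C9 without touching the olefin geometries, and two-phase acid hydrolysis returns the ketone.

Step 4
Reactants: 7 (5E,9E)-1-[(tert-butyldiphenylsilyl)oxy]-6,10,14-trimethylpentadeca-5,9,13-trien-2-one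
Product: 8 (5E,9E,13E)-1-[(tert-butyldiphenylsilyl)oxy]-15-hydroxy-6,10,14-trimethylpentadeca-5,9,13-trien-2-one
Conditions: SeO2 (0.2 equiv), t-BuOOH (3 equiv), salicylic acid (0.1 equiv), CH2Cl2, 0 °C to rt
Reagents that add atoms: tert-butyl hydroperoxide, CC(C)(C)OO
Why: SeO2-catalysed allylic hydroxylation (ene reaction, then [2,3]-shift) is expected to prefer the terminal isopropylidene group and to oxidise its (E)-methyl, which sets the 18E allylic alcohol.

Step 5
Reactants: 8 (5E,9E,13E)-1-[(tert-butyldiphenylsilyl)oxy]-15-hydroxy-6,10,14-trimethylpentadeca-5,9,13-trien-2-one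
Product: 9 (5E,9E,13E)-1,15-bis[(tert-butyldiphenylsilyl)oxy]-6,10,14-trimethylpentadeca-5,9,13-trien-2-one
Conditions: TBDPSCl, imidazole, CH2Cl2, rt
Reagents that add atoms: tert-butyl(chloro)diphenylsilane, CC(C)(C)[Si](Cl)(c1ccccc1)c1ccccc1
Why: Routine silylation gives both primary alcohols the same robust protecting group for one final deprotection.

Step 6
Reactants: 10 3-chloropropanoyl chloride; 11 bis(trimethylsilyl)acetylene
Product: 12 5-chloro-1-(trimethylsilyl)pent-1-yn-3-one
Conditions: AlCl3, CH2Cl2, 0 °C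
Reagents that add atoms: none
Why: Friedel–Crafts-type acylation of the bis-silyl alkyne with ipso-desilylation gives the silyl ynone in one operation.

Step 7
Reactants: 12 5-chloro-1-(trimethylsilyl)pent-1-yn-3-one
Product: 13 (S)-5-chloro-1-(trimethylsilyl)pent-1-yn-3-ol
Conditions: Ru[(S,S)-TsDPEN](p-cymene) (1 mol %, 16-electron amido complex of divalent ruthenium), i-PrOH, rt
Reagents that add atoms: none
Why: In the Noyori asymmetric transfer hydrogenation of alkynyl ketones the alkynyl group takes the role of the aryl group of aryl ketones, so the (S,S)-catalyst should give the (S)-carbinol (future C4), and the base-free catalyst avoids loss of HCl from the β-chloro ketone.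

Step 8
Reactants: 13 (S)-5-chloro-1-(trimethylsilyl)pent-1-yn-3-ol
Product: 14 (S)-5-chloro-3-[(triethylsilyl)oxy]-1-(trimethylsilyl)pent-1-yne
Conditions: TESCl, imidazole, CH2Cl2, 0 °C
Reagents that add atoms: chlorotriethylsilane, CC[Si](Cl)(CC)CC
Why: The triethylsilyl ether tolerates ylide chemistry and can later be removed in the presence of the primary tert-butyldiphenylsilyl ethers.

Step 9
Reactants: 14 (S)-5-chloro-3-[(triethylsilyl)oxy]-1-(trimethylsilyl)pent-1-yne
Product: 16 [(S)-3-[(triethylsilyl)oxy]-5-(trimethylsilyl)pent-4-yn-1-yl]triphenylphosphonium iodide, via primary iodide 15 (not isolated)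
Conditions: NaI, PPh3, i-Pr2NEt (0.1 equiv), MeCN, reflux
Reagents that add atoms: triphenylphosphine, c1ccc(cc1)P(c1ccccc1)c1ccccc1; sodium iodide, [Na+].[I-]
Why: Finkelstein exchange activates the primary chloride and SN2 quaternisation of the phosphine follows in the same flask, with a trace of amine scavenging any acid that would cleave the silyl ether.

Step 10
Reactants: 16 [(S)-3-[(triethylsilyl)oxy]-5-(trimethylsilyl)pent-4-yn-1-yl]triphenylphosphonium iodide; 9 (5E,9E,13E)-1,15-bis[(tert-butyldiphenylsilyl)oxy]-6,10,14-trimethylpentadeca-5,9,13-trien-2-one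
Product: 18 (3S,5Z,9E,13E,17E)-19-[(tert-butyldiphenylsilyl)oxy]-6-{[(tert-butyldiphenylsilyl)oxy]methyl}-10,14,18-trimethyl-3-[(triethylsilyl)oxy]-1-(trimethylsilyl)nonadeca-5,9,13,17-tetraen-1-yne, via phosphorus ylide 17 (not isolated)
Conditions: KN(SiMe3)2, THF, −78 to 0 °C; then 9, −78 °C to rt
Reagents that add atoms: none
Why: The Wittig reaction of a salt-free, non-stabilised ylide with an α-silyloxy ketone is a known route to trisubstituted olefins with the oxygenated CH2 cis to the ylide-derived chain, which is the 6Z geometry of the target; the C4 carbinol centre is not involved.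

Step 11
Reactants: 18 (3S,5Z,9E,13E,17E)-silyl enyne from step 10
Product: 20 (3S,5Z,9E,13E,17E)-19-[(tert-butyldiphenylsilyl)oxy]-6-{[(tert-butyldiphenylsilyl)oxy]methyl}-10,14,18-trimethylnonadeca-5,9,13,17-tetraen-1-yn-3-ol, via terminal alkyne 19 (not isolated)
Conditions: K2CO3 (0.3 equiv), MeOH/THF, rt; then PPTS (1 equiv), rt
Reagents that add atoms: none
Why: Base-mediated methanolysis of the C(sp)–Si bond and then acid-catalysed methanolysis of the triethylsilyl ether are both much faster than cleavage of primary tert-butyldiphenylsilyl ethers, so the terminal alkyne and the C4 hydroxyl are freed selectively.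

Step 12
Reactants: 20 (3S)-propargylic alcohol from step 11
Product: 21 (3S)-methanesulfonate of 20
Conditions: MsCl, Et3N, CH2Cl2, −78 to −40 °C; used crude
Reagents that add atoms: methanesulfonyl chloride, CS(=O)(=O)Cl
Why: Sulfonylation at oxygen retains the C4 configuration and provides the leaving group for the SN2′ oxidative addition.

Step 13
Reactants: 21 (3S)-methanesulfonate of 20
Product: 22 (aR,6Z,10E,14E,18E)-20-[(tert-butyldiphenylsilyl)oxy]-7-{[(tert-butyldiphenylsilyl)oxy]methyl}-11,15,19-trimethylicosa-2,3,6,10,14,18-hexaenoic acid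
Conditions: Pd(PPh3)4 (5 mol %, zerovalent palladium), CO (1 atm), 2,6-lutidine, THF/H2O 10:1, rt
Reagents that add atoms: carbon monoxide, [C-]#[O+]; water, O
Why: Palladium-catalysed hydroxycarbonylation of a propargylic mesylate proceeds by anti SN2′ oxidative addition at the alkyne terminus C2, CO insertion with retention and hydrolysis of the acylpalladium, so the (S)-carbinol should be translated into the (aR)-2,3-allenoic acid while C1 is added.

Step 14
Reactants: 22 (aR)-2,3-allenoic acid from step 13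
Product: 23 (R)-5-[(2Z,6E,10E,14E)-16-[(tert-butyldiphenylsilyl)oxy]-3-{[(tert-butyldiphenylsilyl)oxy]methyl}-7,11,15-trimethylhexadeca-2,6,10,14-tetraen-1-yl]-4-iodofuran-2(5H)-one
Conditions: I2 (1.1 equiv), NaHCO3, MeCN, −20 to 0 °C, dark
Reagents that add atoms: iodine, II
Why: Iodine forms an iodonium ion on the distal C3=C4 π bond of the allene on the face away from the carboxylate, and the carboxylate oxygen attacks C4 within the plane of the C2 substituents (anti oxy-iodination), so O–C4 and C3–I form together and C2=C3 remains as the ring olefin. The closest known reaction type is the iodolactonisation of 2,3-allenoic acids to 4-iodofuran-2(5H)-ones with axial-to-central chirality transfer. The five-membered lactone closes in the 5-endo-trig mode, which is feasible for an allene because the attacked π orbital lies in the plane of the forming ring. The new stereocentre C4 is controlled by the allene axis alone: the oxygen can reach C4 only from the side on which the carboxyl group sits, so the (aR)-axis should give (R)-C4 whatever the electrophile. The step needs regioselectivity (oxygen to C4, iodine to C3), secured by the tether and the electron-poor C2=C3 bond, and chemoselectivity over the four trisubstituted olefins, secured because iodonium formation on an isolated olefin with no positioned nucleophile is reversible under buffered, water-free conditions with about one equivalent of I2 at low temperature. Racemisation through an open allyl cation is not expected because C4 carries only an alkyl group.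

Step 15
Reactants: 23 (R)-β-iodobutenolide from step 14
Product: 24 (R)-5-[(2Z,6E,10E,14E)-16-[(tert-butyldiphenylsilyl)oxy]-3-{[(tert-butyldiphenylsilyl)oxy]methyl}-7,11,15-trimethylhexadeca-2,6,10,14-tetraen-1-yl]-4-(hydroxymethyl)furan-2(5H)-one
Conditions: Bu3SnCH2OH (1.5 equiv), Pd2(dba)3 (2.5 mol %), AsPh3 (10 mol %), dioxane, 70 °C
Reagents that add atoms: (tributylstannyl)methanol, CCCC[Sn](CO)(CCCC)CCCC
Why: Stille coupling of the electron-poor vinyl iodide with the hydroxymethylstannane installs the β-CH2OH under neutral conditions that should leave the base-sensitive C4–H untouched.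

Step 16
Reactants: 24 bis-silyl ether of the target
Product: 25 hippolide F, (R)-5-[(2Z,6E,10E,14E)-16-hydroxy-3-(hydroxymethyl)-7,11,15-trimethylhexadeca-2,6,10,14-tetraen-1-yl]-4-(hydroxymethyl)furan-2(5H)-one
Conditions: HF·pyridine, pyridine, THF, 0 °C to rt
Reagents that add atoms: none
Why: Buffered fluoride cleavage of the two primary silyl ethers avoids basic conditions that could epimerise C4 or cause translactonisation onto the neighbouring CH2OH.

**Compound list**

1 | hydroxyacetone | CC(=O)CO | starting material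
2 | 1-[(tert-butyldiphenylsilyl)oxy]propan-2-one | CC(=O)CO[Si](c1ccccc1)(c1ccccc1)C(C)(C)C | intermediate
3 | N,N-dimethylhydrazone of 2 (C=N geometry not defined) | CC(CO[Si](c1ccccc1)(c1ccccc1)C(C)(C)C)=NN(C)C | intermediate
4 | (2E,6E)-farnesyl bromide | CC(C)=CCC/C(C)=C/CC/C(C)=C/CBr | starting material
5 | lithium aza-enolate of 3 (deprotonated at the methyl carbon) | [Li]N(N(C)C)C(=C)CO[Si](c1ccccc1)(c1ccccc1)C(C)(C)C | intermediate
6 | N,N-dimethylhydrazone of ketone 7 | CC(C)=CCC/C(C)=C/CC/C(C)=C/CCC(CO[Si](c1ccccc1)(c1ccccc1)C(C)(C)C)=NN(C)C | intermediate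
7 | (5E,9E)-1-[(tert-butyldiphenylsilyl)oxy]-6,10,14-trimethylpentadeca-5,9,13-trien-2-one | CC(C)=CCC/C(C)=C/CC/C(C)=C/CCC(=O)CO[Si](c1ccccc1)(c1ccccc1)C(C)(C)C | intermediate
8 | (5E,9E,13E)-1-[(tert-butyldiphenylsilyl)oxy]-15-hydroxy-6,10,14-trimethylpentadeca-5,9,13-trien-2-one | C/C(=C\CC/C(C)=C/CC/C(C)=C/CCC(=O)CO[Si](c1ccccc1)(c1ccccc1)C(C)(C)C)CO | intermediate
9 | (5E,9E,13E)-1,15-bis[(tert-butyldiphenylsilyl)oxy]-6,10,14-trimethylpentadeca-5,9,13-trien-2-one | C/C(=C\CC/C(C)=C/CC/C(C)=C/CCC(=O)CO[Si](c1ccccc1)(c1ccccc1)C(C)(C)C)CO[Si](c1ccccc1)(c1ccccc1)C(C)(C)C | intermediate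
10 | 3-chloropropanoyl chloride | O=C(Cl)CCCl | starting material
11 | bis(trimethylsilyl)acetylene | C[Si](C)(C)C#C[Si](C)(C)C | starting material
12 | 5-chloro-1-(trimethylsilyl)pent-1-yn-3-one | C[Si](C)(C)C#CC(=O)CCCl | intermediate
13 | (S)-5-chloro-1-(trimethylsilyl)pent-1-yn-3-ol | C[Si](C)(C)C#C[C@@H](O)CCCl | intermediate
14 | (S)-5-chloro-3-[(triethylsilyl)oxy]-1-(trimethylsilyl)pent-1-yne | C[Si](C)(C)C#C[C@@H](O[Si](CC)(CC)CC)CCCl | intermediate
15 | (S)-5-iodo-3-[(triethylsilyl)oxy]-1-(trimethylsilyl)pent-1-yne | C[Si](C)(C)C#C[C@@H](O[Si](CC)(CC)CC)CCI | intermediate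
16 | [(S)-3-[(triethylsilyl)oxy]-5-(trimethylsilyl)pent-4-yn-1-yl]triphenylphosphonium iodide | C[Si](C)(C)C#C[C@@H](O[Si](CC)(CC)CC)CC[P+](c1ccccc1)(c1ccccc1)c1ccccc1.[I-] | intermediate
17 | triphenylphosphonium ylide from 16 | C[Si](C)(C)C#C[C@@H](O[Si](CC)(CC)CC)CC=P(c1ccccc1)(c1ccccc1)c1ccccc1 | intermediate
18 | (3S,5Z,9E,13E,17E)-19-[(tert-butyldiphenylsilyl)oxy]-6-{[(tert-butyldiphenylsilyl)oxy]methyl}-10,14,18-trimethyl-3-[(triethylsilyl)oxy]-1-(trimethylsilyl)nonadeca-5,9,13,17-tetraen-1-yne | C/C(=C\CC/C(C)=C/CC/C(C)=C/CC/C(=C/C[C@H](O[Si](CC)(CC)CC)C#C[Si](C)(C)C)CO[Si](c1ccccc1)(c1ccccc1)C(C)(C)C)CO[Si](c1ccccc1)(c1ccccc1)C(C)(C)C | intermediate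
19 | terminal alkyne from 18 (C-desilylated, triethylsilyl ether retained) | C/C(=C\CC/C(C)=C/CC/C(C)=C/CC/C(=C/C[C@H](O[Si](CC)(CC)CC)C#C)CO[Si](c1ccccc1)(c1ccccc1)C(C)(C)C)CO[Si](c1ccccc1)(c1ccccc1)C(C)(C)C | intermediate
20 | (3S,5Z,9E,13E,17E)-19-[(tert-butyldiphenylsilyl)oxy]-6-{[(tert-butyldiphenylsilyl)oxy]methyl}-10,14,18-trimethylnonadeca-5,9,13,17-tetraen-1-yn-3-ol | C/C(=C\CC/C(C)=C/CC/C(C)=C/CC/C(=C/C[C@H](O)C#C)CO[Si](c1ccccc1)(c1ccccc1)C(C)(C)C)CO[Si](c1ccccc1)(c1ccccc1)C(C)(C)C | intermediate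
21 | (3S)-methanesulfonate of 20 | C/C(=C\CC/C(C)=C/CC/C(C)=C/CC/C(=C/C[C@H](OS(C)(=O)=O)C#C)CO[Si](c1ccccc1)(c1ccccc1)C(C)(C)C)CO[Si](c1ccccc1)(c1ccccc1)C(C)(C)C | intermediate
22 | (aR,6Z,10E,14E,18E)-20-[(tert-butyldiphenylsilyl)oxy]-7-{[(tert-butyldiphenylsilyl)oxy]methyl}-11,15,19-trimethylicosa-2,3,6,10,14,18-hexaenoic acid | C/C(=C\CC/C(C)=C/CC/C(C)=C/CC/C(=C/CC([H])=[C@]=C([H])C(=O)O)CO[Si](c1ccccc1)(c1ccccc1)C(C)(C)C)CO[Si](c1ccccc1)(c1ccccc1)C(C)(C)C | intermediate
23 | (R)-5-[(2Z,6E,10E,14E)-16-[(tert-butyldiphenylsilyl)oxy]-3-{[(tert-butyldiphenylsilyl)oxy]methyl}-7,11,15-trimethylhexadeca-2,6,10,14-tetraen-1-yl]-4-iodofuran-2(5H)-one | C/C(=C\CC/C(C)=C/CC/C(C)=C/CC/C(=C/C[C@H]1OC(=O)C=C1I)CO[Si](c1ccccc1)(c1ccccc1)C(C)(C)C)CO[Si](c1ccccc1)(c1ccccc1)C(C)(C)C | intermediate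
24 | (R)-5-[(2Z,6E,10E,14E)-16-[(tert-butyldiphenylsilyl)oxy]-3-{[(tert-butyldiphenylsilyl)oxy]methyl}-7,11,15-trimethylhexadeca-2,6,10,14-tetraen-1-yl]-4-(hydroxymethyl)furan-2(5H)-one | C/C(=C\CC/C(C)=C/CC/C(C)=C/CC/C(=C/C[C@H]1OC(=O)C=C1CO)CO[Si](c1ccccc1)(c1ccccc1)C(C)(C)C)CO[Si](c1ccccc1)(c1ccccc1)C(C)(C)C | intermediate
25 | hippolide F | C/C(=C\CC/C(C)=C/CC/C(C)=C/CC/C(=C/C[C@H]1OC(=O)C=C1CO)CO)CO | target

**Summary**

Total step count: 16. Longest linear sequence: 12 steps (steps 1–5 and 10–16); fragment B (steps 6–9) joins at step 10.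

Steps most likely to fail:

1. Step 14 (ring closure). Electrophilic iodine may be consumed by iodofunctionalisation or cation–olefin cyclisation of the four trisubstituted olefins, or the iodonium ion may open reversibly and erode the axial chirality before the ring closes. Fallback with carbophilic instead of halophilic activation: setting out from 22, Ph3PAuNTf2 (5 mol %, monovalent gold) in CH2Cl2 at −20 °C with N-iodosuccinimide should activate only the allene. The carboxyl oxygen attacks C4 anti to gold (same O–C4 bond, same transfer of chirality), and the vinylgold species is trapped by iododeauration. The route is rejoined at 23 and no new compound is made on the way (F0).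

2. Step 13 (hydroxycarbonylation). The allenyl/propargyl-palladium intermediate may undergo β-hydride elimination to a conjugated enyne or equilibrate with loss of chirality transfer, and the 2,3-dienoic acid may isomerise to the conjugated 2,4-dienoic acid. Fallback without palladium, with the axis set by a catalyst, setting out from ketone 9 and returning at 23:
   - Ketone 9 is condensed in a Wittig reaction (KN(SiMe3)2, THF) with [4-(trimethylsilyl)but-3-yn-1-yl]triphenylphosphonium bromide F1, made from commercial (4-bromobut-1-yn-1-yl)trimethylsilane and PPh3, to give the silylated skipped enyne F2.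
   - K2CO3 in MeOH gives the terminal 1,4-enyne F3.
   - Coupling with tert-butyl diazoacetate under CuI catalysis (copper iodide, MeCN, rt) gives the tert-butyl 3-alkynoate F4.
   - A C2-symmetric chiral bicyclic guanidine (2,6-di-tert-butyl-hexahydroimidazo[1,2-a]imidazole, in the enantiomeric form that leads to the aR axis) mediates an enantioselective 1,3-proton shift to the tert-butyl (aR)-allenoate F5.
   - F5 is submitted to the same iodolactonisation (I2, NaHCO3, MeCN), in which the tert-butyl group is lost from the oxocarbenium intermediate, and the route is rejoined at 23.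

3. Step 4 (allylic oxidation). Oxidation may also occur at the allylic positions of the two internal olefins, or run on to the enal, giving low conversion to 8. Fallback that installs the ω-oxygen before the chain meets the ketone, setting out from hydrazone 3 and returning at 9:
   - Commercial (2E,6E)-farnesol is acetylated (Ac2O, pyridine) to (2E,6E)-farnesyl acetate F6.
   - SeO2/t-BuOOH oxidation, here helped by the allylic acetate that deactivates the proximal olefin, gives (2E,6E,10E)-12-hydroxyfarnesyl acetate F7.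
   - TBDPSCl/imidazole gives the silyl ether F8.
   - K2CO3/MeOH gives the allylic alcohol F9.
   - CBr4/PPh3 gives the ω-silyloxy farnesyl bromide F10.
   - Alkylation of the aza-enolate 5 (from 3) with F10 gives the bis-silyloxy hydrazone F11, which is hydrolysed with aqueous oxalic acid directly to 9.

**Further compounds**

F0 | step 14 | none | none
F1 | step 13 | [4-(trimethylsilyl)but-3-yn-1-yl]triphenylphosphonium bromide | C[Si](C)(C)C#CCC[P+](c1ccccc1)(c1ccccc1)c1ccccc1.[Br-]
F2 | step 13 | (4Z,8E,12E,16E)-18-[(tert-butyldiphenylsilyl)oxy]-5-{[(tert-butyldiphenylsilyl)oxy]methyl}-9,13,17-trimethyl-1-(trimethylsilyl)octadeca-4,8,12,16-tetraen-1-yne | C/C(=C\CC/C(C)=C/CC/C(C)=C/CC/C(=C/CC#C[Si](C)(C)C)CO[Si](c1ccccc1)(c1ccccc1)C(C)(C)C)CO[Si](c1ccccc1)(c1ccccc1)C(C)(C)C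
F3 | step 13 | (4Z,8E,12E,16E)-18-[(tert-butyldiphenylsilyl)oxy]-5-{[(tert-butyldiphenylsilyl)oxy]methyl}-9,13,17-trimethyloctadeca-4,8,12,16-tetraen-1-yne | C/C(=C\CC/C(C)=C/CC/C(C)=C/CC/C(=C/CC#C)CO[Si](c1ccccc1)(c1ccccc1)C(C)(C)C)CO[Si](c1ccccc1)(c1ccccc1)C(C)(C)C
F4 | step 13 | tert-butyl (6Z,10E,14E,18E)-20-[(tert-butyldiphenylsilyl)oxy]-7-{[(tert-butyldiphenylsilyl)oxy]methyl}-11,15,19-trimethylicosa-6,10,14,18-tetraen-3-ynoate | C/C(=C\CC/C(C)=C/CC/C(C)=C/CC/C(=C/CC#CCC(=O)OC(C)(C)C)CO[Si](c1ccccc1)(c1ccccc1)C(C)(C)C)CO[Si](c1ccccc1)(c1ccccc1)C(C)(C)C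
F5 | step 13 | tert-butyl (aR,6Z,10E,14E,18E)-20-[(tert-butyldiphenylsilyl)oxy]-7-{[(tert-butyldiphenylsilyl)oxy]methyl}-11,15,19-trimethylicosa-2,3,6,10,14,18-hexaenoate | C/C(=C\CC/C(C)=C/CC/C(C)=C/CC/C(=C/CC([H])=[C@]=C([H])C(=O)OC(C)(C)C)CO[Si](c1ccccc1)(c1ccccc1)C(C)(C)C)CO[Si](c1ccccc1)(c1ccccc1)C(C)(C)C
F6 | step 4 | (2E,6E)-farnesyl acetate | CC(C)=CCC/C(C)=C/CC/C(C)=C/COC(C)=O
F7 | step 4 | (2E,6E,10E)-12-hydroxyfarnesyl acetate | C/C(=C\CC/C(C)=C/CC/C(C)=C/COC(C)=O)CO
F8 | step 4 | (2E,6E,10E)-12-[(tert-butyldiphenylsilyl)oxy]farnesyl acetate | C/C(=C\CC/C(C)=C/CC/C(C)=C/COC(C)=O)CO[Si](c1ccccc1)(c1ccccc1)C(C)(C)C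
F9 | step 4 | (2E,6E,10E)-12-[(tert-butyldiphenylsilyl)oxy]-3,7,11-trimethyldodeca-2,6,10-trien-1-ol | C/C(=C\CC/C(C)=C/CC/C(C)=C/CO)CO[Si](c1ccccc1)(c1ccccc1)C(C)(C)C
F10 | step 4 | (2E,6E,10E)-12-[(tert-butyldiphenylsilyl)oxy]farnesyl bromide | C/C(=C\CC/C(C)=C/CC/C(C)=C/CBr)CO[Si](c1ccccc1)(c1ccccc1)C(C)(C)C
F11 | step 4 | N,N-dimethylhydrazone of ketone 9 | C/C(=C\CC/C(C)=C/CC/C(C)=C/CCC(CO[Si](c1ccccc1)(c1ccccc1)C(C)(C)C)=NN(C)C)CO[Si](c1ccccc1)(c1ccccc1)C(C)(C)C
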